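## Retrosynthetic overview

- Last events: global hydrogenolysis (17 benzyl ethers, 3 aryl bromides); before it the B-C4→C-C8 bond, made by soft (thiophilic) activation of a C4 sulfide in an A–B dimer towards a perbenzylated epicatechin-(4β→8)-epicatechin dimer (units C–D, from two epicatechin units); before that the A-C4→B-C6 bond, made by hard activation of a catechin C4 ether.
- Unit B is built de novo. Its pyran ring is the only ring constructed and is closed by the O1–C8a bond in a one-pot three-component operation: aryllithium plus Weinreb amide (C4–C4a), aryne across C8–C8a, closure by the C2 alkoxide at C8a, bromination of the C8 carbanion.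
- Enabling feature: in ring A of unit B, C8a (bearing O1) lies between C4a (bearing C4) and a C8 that is unsubstituted in the target and flanked by the C7 oxygen. An aryne across C8–C8a is therefore polarised by the C7 ether and held by the C4a tether so that O1 enters at C8a. The carbanion left at C8 takes a bromine cap that later forces unit A onto C6 (the rare 4→6 link) and is removed in the last step.
- Because the aryl C8a–O bond, not the benzylic C2–O bond, is formed, the syn (2S,3R) aldol stereochemistry maps without inversion onto the 2,3-cis (epicatechin) ring. Ring order: rings of A, C and D from the chiral pool, ring A of B from 1,3,5-trifluorobenzene, pyran ring of B in step 6.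

Key step: step 6

Remark: where C4 of a flavan unit is ionised in the following step its configuration is immaterial; the C4 ethers are drawn in the configuration expected from the oxidation, and the C4 alcohol of unit B is carried as a mixture of C4 epimers.

## Route

Step 1
Reactants: 1 1,3,5-trifluorobenzene
Product: 2 1,3-bis(benzyloxy)-5-fluorobenzene
Conditions: BnOH (2.1 equiv), NaH, NMP, 0 → 80 °C
Reagents that add atoms: benzyl alcohol, OCc1ccccc1
Why: Twofold nucleophilic aromatic substitution of fluoride by benzyloxide, in which each alkoxy group introduced slows the next displacement so that the reaction should stop at the bis-ether with one fluorine left.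

Step 2
Reactants: 2 1,3-bis(benzyloxy)-5-fluorobenzene
Product: 3 1,5-bis(benzyloxy)-2-bromo-3-fluorobenzene
Conditions: NBS (1.0 equiv), MeCN, 0 °C → rt
Reagents that add atoms: N-bromosuccinimide, O=C1CCC(=O)N1Br
Why: Electrophilic aromatic bromination, which on 1-fluoro-3,5-dialkoxybenzenes is expected para to one alkoxy group and ortho to the small fluorine, placing bromine between F and OBn.

Step 3
Reactants: 4 (S)-4-benzyloxazolidin-2-one; 5 (benzyloxy)acetyl chloride
Product: 6 (S)-4-benzyl-3-[(benzyloxy)acetyl]oxazolidin-2-one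
Conditions: n-BuLi, THF, −78 °C
Reagents that add atoms: none
Why: N-acylation of the lithiated oxazolidinone by the acid chloride, the standard entry to imides for auxiliary-controlled aldol chemistry, with no stereocentre touched.

Step 4
Reactants: 6 (S)-4-benzyl-3-[(benzyloxy)acetyl]oxazolidin-2-one; 7 3,4-bis(benzyloxy)benzaldehyde
Product: 8 (S)-4-benzyl-3-[(2S,3R)-2-(benzyloxy)-3-[3,4-bis(benzyloxy)phenyl]-3-hydroxypropanoyl]oxazolidin-2-one
Conditions: Bu2BOTf, i-Pr2NEt, CH2Cl2, −78 → 0 °C; then pH 7 buffer, MeOH, H2O2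
Reagents that add atoms: none
Why: Evans syn-aldol reaction of the glycolate imide, in which boron-mediated Z enolisation and a chair-like Zimmerman–Traxler transition state on the face opposite the auxiliary benzyl group set both new centres (2S,3R, syn) under auxiliary control.

Step 5
Reactants: 8 (S)-4-benzyl-3-[(2S,3R)-2-(benzyloxy)-3-[3,4-bis(benzyloxy)phenyl]-3-hydroxypropanoyl]oxazolidin-2-one
Product: 9 (2S,3R)-2-(benzyloxy)-3-[3,4-bis(benzyloxy)phenyl]-3-hydroxy-N-methoxy-N-methylpropanamide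
Conditions: MeNHOMe·HCl, AlMe3, CH2Cl2, −20 → 0 °C; aq. HCl work-up
Reagents that add atoms: N,O-dimethylhydroxylamine hydrochloride, CNOC.Cl
Why: Weinreb amide formation by aluminium amide transamidation, which cleaves the imide at the exocyclic carbonyl with assistance of the free β-hydroxyl and leaves both stereocentres untouched.

Step 6
Reactants: 3 1,5-bis(benzyloxy)-2-bromo-3-fluorobenzene; 9 (2S,3R)-2-(benzyloxy)-3-[3,4-bis(benzyloxy)phenyl]-3-hydroxy-N-methoxy-N-methylpropanamide
Product: 14 (2R,3S)-3,5,7-tris(benzyloxy)-2-[3,4-bis(benzyloxy)phenyl]-8-bromochroman-4-one, via aryllithium 10 (not isolated), via hemiaminal dialkoxide 11 (not isolated), via aryne 12 (not isolated), via C8 aryllithium 13 (not isolated)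
Conditions: 9, lithium 2,2,6,6-tetramethylpiperidide (LiTMP, 1.0 equiv), THF, −78 °C; 3, n-BuLi, THF, −78 °C, then transfer, −78 → −60 °C; LiTMP (1.5 equiv), −78 → −10 °C; (BrCCl2)2, −78 °C; AcOH, then H2O
Reagents that add atoms: 1,2-dibromo-1,1,2,2-tetrachloroethane, BrC(Cl)(Cl)C(Cl)(Cl)Br
Why: Proposed new method: bromine–lithium exchange on 3 gives the ortho-fluoro aryllithium 10, which acylates the Weinreb amide of 9 (held as its lithium alkoxide) to the chelated adduct 11, so that C4 stays masked against enolisation and retro-aldol cleavage; LiTMP then removes the only proton flanked by F and OBn (C8–H), loss of LiF gives aryne 12, the tethered C2 alkoxide adds at C8a, and the resulting aryllithium 13 is brominated before work-up releases the C4 ketone. The closest known reaction types are aryne ring closures of tethered alkoxides or amides with electrophilic capture of the new aryllithium, and additions of ortho-fluoro aryllithiums to Weinreb amides, here telescoped into one operation. The pyran ring is closed in a 6-exo-dig sense with respect to the aryne (C8a inside the new ring, C8 outside), closure at C8 being geometrically impossible. No stereocentre is created: C2 and C3 come from the aldol and are not touched because the aryl C8a–O bond and not the benzylic C2–O bond is formed, so the syn arrangement should appear as the 2,3-cis ring. The regioselectivity needed (O at C8a, Br at C8) is secured twice, by the tether and by the C7 benzyloxy group beside the triple bond, which directs the nucleophile to the remote aryne carbon and places the carbanion next to oxygen. The chemoselectivity rests on the order of acidities (C8–H between F and O well above C6–H between two ethers and the benzylic CH2 groups) and on the low temperature of the first stages, at which 10 does not yet lose LiF.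

Step 7
Reactants: 14 (2R,3S)-3,5,7-tris(benzyloxy)-2-[3,4-bis(benzyloxy)phenyl]-8-bromochroman-4-one
Product: 15 8-bromo-3,5,7,3',4'-penta-O-benzyl-epicatechin-4-ol (C4 epimer mixture)
Conditions: NaBH4, THF/MeOH, −20 °C
Reagents that add atoms: none
Why: Hydride reduction of the aryl ketone at low temperature, chosen to outrun base-induced epimerisation at C3, the new C4 centre being formed as a mixture that is immaterial because C4 is ionised in step 8.

Step 8
Reactants: 15 8-bromo-3,5,7,3',4'-penta-O-benzyl-epicatechin-4-ol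
Product: 16 8-bromo-3,5,7,3',4'-penta-O-benzyl-4β-[(2,6-dimethylphenyl)sulfanyl]-epicatechin
Conditions: 2,6-Me2C6H3SH, BF3·OEt2 (0.3 equiv), CH2Cl2, −78 → −30 °C
Reagents that add atoms: 2,6-dimethylbenzenethiol, Cc1cccc(C)c1S
Why: Acid-promoted SN1 thiolysis at the oxygen-activated benzylic C4, the thiol adding anti to the 3-benzyloxy and 2-aryl groups (4β, 3,4-trans) to give a sulfide leaving group that is inert to hard Lewis acids (orthogonal activation).

Step 9
Reactants: 17 (+)-catechin
Product: 18 5,7,3',4'-tetra-O-benzyl-(+)-catechin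
Conditions: BnBr, K2CO3, DMF, rt
Reagents that add atoms: benzyl bromide, BrCc1ccccc1
Why: Williamson etherification selective for the four phenols, the secondary 3-hydroxyl not being deprotonated by K2CO3.

Step 10
Reactants: 18 5,7,3',4'-tetra-O-benzyl-(+)-catechin
Product: 19 5,7,3',4'-tetra-O-benzyl-4β-(2-ethoxyethoxy)-(+)-catechin
Conditions: DDQ, 2-ethoxyethanol, CH2Cl2, rt
Reagents that add atoms: 2-ethoxyethanol, CCOCCO
Why: DDQ benzylic oxidation (hydride abstraction at C4 and capture of the cation by the alcohol), the standard C4 activation of benzylated flavan-3-ols, expected to give the 3,4-cis ether whose configuration is lost later.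

Step 11
Reactants: 19 5,7,3',4'-tetra-O-benzyl-4β-(2-ethoxyethoxy)-(+)-catechin
Product: 20 6,8-dibromo-5,7,3',4'-tetra-O-benzyl-4β-(2-ethoxyethoxy)-(+)-catechin
Conditions: NBS (2.05 equiv), CH2Cl2, −20 → 0 °C
Reagents that add atoms: N-bromosuccinimide, O=C1CCC(=O)N1Br
Why: Electrophilic aromatic bromination of the two activated free positions of ring A (C8, then C6), which caps unit A against self-condensation in steps 12 and 16.

Step 12
Reactants: 20 6,8-dibromo-5,7,3',4'-tetra-O-benzyl-4β-(2-ethoxyethoxy)-(+)-catechin; 16 8-bromo-3,5,7,3',4'-penta-O-benzyl-4β-[(2,6-dimethylphenyl)sulfanyl]-epicatechin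
Product: 21 [6,8-dibromo-5,7,3',4'-tetra-O-benzylcatechin]-(4α→6)-[8-bromo-3,5,7,3',4'-penta-O-benzyl-4β-(2,6-dimethylphenylsulfanyl)epicatechin]
Conditions: BF3·OEt2, CH2Cl2, −78 → −40 °C
Reagents that add atoms: none
Why: Lewis acid mediated Friedel–Crafts-type flavan coupling (SN1 at C4 of 20), in which C6 is the only nucleophilic position left on 16 because C8 carries bromine, the C4 sulfide of 16 is not ionised by the hard Lewis acid, and the arene adds trans to the 3-hydroxyl of the catechin cation (4α).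

Step 13
Reactants: 22 (−)-epicatechin
Product: 23 5,7,3',4'-tetra-O-benzyl-(−)-epicatechin
Conditions: BnBr, K2CO3, DMF, rt
Reagents that add atoms: benzyl bromide, BrCc1ccccc1
Why: Williamson etherification selective for the four phenols, as in step 9.

Step 14
Reactants: 23 5,7,3',4'-tetra-O-benzyl-(−)-epicatechin
Product: 24 5,7,3',4'-tetra-O-benzyl-4β-(2-ethoxyethoxy)-(−)-epicatechin
Conditions: DDQ, 2-ethoxyethanol, CH2Cl2, rt
Reagents that add atoms: 2-ethoxyethanol, CCOCCO
Why: DDQ benzylic oxidation with capture of the C4 cation by the alcohol anti to the 2,3-cis substituents, expected to give the 3,4-trans (4β) ether.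

Step 15
Reactants: 24 5,7,3',4'-tetra-O-benzyl-4β-(2-ethoxyethoxy)-(−)-epicatechin; 23 5,7,3',4'-tetra-O-benzyl-(−)-epicatechin
Product: 25 [5,7,3',4'-tetra-O-benzylepicatechin]-(4β→8)-[5,7,3',4'-tetra-O-benzylepicatechin] (octa-O-benzyl procyanidin B2)
Conditions: TMSOTf (0.1 equiv), CH2Cl2, −78 °C; 23 in fourfold excess (recovered)
Reagents that add atoms: none
Why: Lewis acid catalysed flavan coupling in which C8, the most nucleophilic position of 23, attacks the epicatechin C4 cation anti to the 2-aryl and 3-hydroxyl groups, setting the 4β→8 bond, the excess of 23 suppressing oligomerisation.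

Step 16
Reactants: 21 [6,8-dibromo-5,7,3',4'-tetra-O-benzylcatechin]-(4α→6)-[8-bromo-3,5,7,3',4'-penta-O-benzyl-4β-(2,6-dimethylphenylsulfanyl)epicatechin]; 25 octa-O-benzyl procyanidin B2
Product: 26 perbenzylated tribromo tetramer (units A–B–C–D, see list)
Conditions: I2, Ag2O, CH2Cl2, −78 → 0 °C
Reagents that add atoms: none
Why: Thiophilic (soft) activation of the C4 sulfide gives the epicatechin-type C4 cation of unit B, which should be captured by C8 of the upper unit of 25 (its most nucleophilic position) anti to the 3-benzyloxy and 2-aryl groups, setting the 4β→8 bond, while the bromine caps on unit A and on ring A of unit B prevent self-condensation of the electrophile.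

Step 17
Reactants: 26 perbenzylated tribromo tetramer
Product: 27 CNP0228086.1
Conditions: H2 (1 atm), Pd(OH)2/C, Et3N, THF/MeOH/H2O, rt
Reagents that add atoms: none
Why: Catalytic hydrogenolysis removes all seventeen benzyl ethers and the three aryl bromides in one operation, triethylamine taking up the HBr so that the acid-labile interflavan bonds and all stereocentres should survive.

## Compound list

1 | 1,3,5-trifluorobenzene | Fc1cc(F)cc(F)c1 | starting material
2 | 1,3-bis(benzyloxy)-5-fluorobenzene | Fc1cc(OCc2ccccc2)cc(OCc2ccccc2)c1 | intermediate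
3 | 1,5-bis(benzyloxy)-2-bromo-3-fluorobenzene | Fc1cc(OCc2ccccc2)cc(OCc2ccccc2)c1Br | intermediate
4 | (S)-4-benzyloxazolidin-2-one | O=C1N[C@@H](Cc2ccccc2)CO1 | starting material
5 | (benzyloxy)acetyl chloride | ClC(=O)COCc1ccccc1 | starting material
6 | (S)-4-benzyl-3-[(benzyloxy)acetyl]oxazolidin-2-one | O=C1OC[C@H](Cc2ccccc2)N1C(=O)COCc1ccccc1 | intermediate
7 | 3,4-bis(benzyloxy)benzaldehyde | O=Cc1ccc(OCc2ccccc2)c(OCc2ccccc2)c1 | starting material
8 | (S)-4-benzyl-3-[(2S,3R)-2-(benzyloxy)-3-[3,4-bis(benzyloxy)phenyl]-3-hydroxypropanoyl]oxazolidin-2-one (syn aldol) | O=C1OC[C@H](Cc2ccccc2)N1C(=O)[C@@H](OCc1ccccc1)[C@@H](c1ccc(OCc2ccccc2)c(OCc2ccccc2)c1)O | intermediate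
9 | (2S,3R)-2-(benzyloxy)-3-[3,4-bis(benzyloxy)phenyl]-3-hydroxy-N-methoxy-N-methylpropanamide | CON(C)C(=O)[C@@H](OCc1ccccc1)[C@@H](c1ccc(OCc2ccccc2)c(OCc2ccccc2)c1)O | intermediate
10 | [2,4-bis(benzyloxy)-6-fluorophenyl]lithium | [Li]c1c(F)cc(OCc2ccccc2)cc1OCc1ccccc1 | intermediate
11 | dilithium salt of the N-methoxy-N-methyl hemiaminal from addition of 10 to 9 (C4 epimers) | CON(C)C(O[Li])(c1c(F)cc(OCc2ccccc2)cc1OCc1ccccc1)[C@@H](OCc1ccccc1)[C@@H](c1ccc(OCc2ccccc2)c(OCc2ccccc2)c1)O[Li] | intermediate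
12 | aryne (C8–C8a dehydro) derived from 11 by loss of LiF | CON(C)C(O[Li])(C1=C(OCc2ccccc2)C=C(OCc2ccccc2)C#C1)[C@@H](OCc1ccccc1)[C@@H](c1ccc(OCc2ccccc2)c(OCc2ccccc2)c1)O[Li] | intermediate
13 | 8-lithio-3,5,7-tris(benzyloxy)-2-[3,4-bis(benzyloxy)phenyl]chromane C4 hemiaminal lithium alkoxide (2R,3-cis) | c1c(OCc3ccccc3)c([Li])c2c(c1OCc3ccccc3)C(O[Li])(N(C)OC)[C@@H](OCc3ccccc3)[C@@H](c1ccc(OCc3ccccc3)c(OCc3ccccc3)c1)O2 | intermediate
14 | (2R,3S)-3,5,7-tris(benzyloxy)-2-[3,4-bis(benzyloxy)phenyl]-8-bromochroman-4-one (2,3-cis) | c1c(OCc3ccccc3)c(Br)c2c(c1OCc3ccccc3)C(=O)[C@@H](OCc3ccccc3)[C@@H](c1ccc(OCc3ccccc3)c(OCc3ccccc3)c1)O2 | intermediate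
15 | (2R,3R)-3,5,7-tris(benzyloxy)-2-[3,4-bis(benzyloxy)phenyl]-8-bromochroman-4-ol, 2,3-cis, C4 epimer mixture | c1c(OCc3ccccc3)c(Br)c2c(c1OCc3ccccc3)C(O)[C@@H](OCc3ccccc3)[C@@H](c1ccc(OCc3ccccc3)c(OCc3ccccc3)c1)O2 | intermediate
16 | (2R,3S,4S)-3,5,7-tris(benzyloxy)-2-[3,4-bis(benzyloxy)phenyl]-8-bromo-4-[(2,6-dimethylphenyl)sulfanyl]chromane (2,3-cis, 3,4-trans) | c1c(OCc3ccccc3)c(Br)c2c(c1OCc3ccccc3)[C@H](Sc1c(C)cccc1C)[C@@H](OCc3ccccc3)[C@@H](c1ccc(OCc3ccccc3)c(OCc3ccccc3)c1)O2 | intermediate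
17 | (+)-catechin | Oc1cc(O)c2c(c1)O[C@H](c1ccc(O)c(O)c1)[C@@H](O)C2 | starting material
18 | 5,7,3',4'-tetra-O-benzyl-(+)-catechin | c1ccccc1COc1cc(OCc3ccccc3)c2c(c1)O[C@H](c1ccc(OCc3ccccc3)c(OCc3ccccc3)c1)[C@@H](O)C2 | intermediate
19 | 5,7,3',4'-tetra-O-benzyl-4β-(2-ethoxyethoxy)-(+)-catechin (3,4-cis) | c1ccccc1COc1cc(OCc3ccccc3)c2c(c1)O[C@H](c1ccc(OCc3ccccc3)c(OCc3ccccc3)c1)[C@@H](O)[C@H]2OCCOCC | intermediate
20 | 6,8-dibromo-5,7,3',4'-tetra-O-benzyl-4β-(2-ethoxyethoxy)-(+)-catechin | c1ccccc1COc1c(Br)c(OCc3ccccc3)c2c(c1Br)O[C@H](c1ccc(OCc3ccccc3)c(OCc3ccccc3)c1)[C@@H](O)[C@H]2OCCOCC | intermediate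
21 | [6,8-dibromo-5,7,3',4'-tetra-O-benzylcatechin]-(4α→6)-[8-bromo-3,5,7,3',4'-penta-O-benzyl-4β-(2,6-dimethylphenylsulfanyl)epicatechin] | c1ccccc1COc1c(Br)c(OCc3ccccc3)c2c(c1Br)O[C@H](c1ccc(OCc3ccccc3)c(OCc3ccccc3)c1)[C@@H](O)[C@@H]2c1c(OCc3ccccc3)c(Br)c2c(c1OCc3ccccc3)[C@H](Sc1c(C)cccc1C)[C@@H](OCc3ccccc3)[C@@H](c1ccc(OCc3ccccc3)c(OCc3ccccc3)c1)O2 | intermediate
22 | (−)-epicatechin | Oc1cc(O)c2c(c1)O[C@H](c1ccc(O)c(O)c1)[C@H](O)C2 | starting material
23 | 5,7,3',4'-tetra-O-benzyl-(−)-epicatechin | c1ccccc1COc1cc(OCc3ccccc3)c2c(c1)O[C@H](c1ccc(OCc3ccccc3)c(OCc3ccccc3)c1)[C@H](O)C2 | intermediate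
24 | 5,7,3',4'-tetra-O-benzyl-4β-(2-ethoxyethoxy)-(−)-epicatechin (3,4-trans) | c1ccccc1COc1cc(OCc3ccccc3)c2c(c1)O[C@H](c1ccc(OCc3ccccc3)c(OCc3ccccc3)c1)[C@H](O)[C@H]2OCCOCC | intermediate
25 | octa-O-benzyl procyanidin B2, [tetra-O-benzylepicatechin]-(4β→8)-[tetra-O-benzylepicatechin] | c1ccccc1COc1cc(OCc3ccccc3)c2c(c1)O[C@H](c1ccc(OCc3ccccc3)c(OCc3ccccc3)c1)[C@H](O)[C@H]2c1c(OCc3ccccc3)cc(OCc3ccccc3)c2c1O[C@H](c1ccc(OCc3ccccc3)c(OCc3ccccc3)c1)[C@H](O)C2 | intermediate
26 | perbenzylated tribromo tetramer | c1ccccc1COc1c(Br)c(OCc4ccccc4)c2c(c1Br)O[C@H](c1ccc(OCc4ccccc4)c(OCc4ccccc4)c1)[C@@H](O)[C@@H]2c1c(OCc4ccccc4)c(Br)c2c(c1OCc4ccccc4)[C@H](c1c(OCc4ccccc4)cc(OCc4ccccc4)c3c1O[C@H](c1ccc(OCc4ccccc4)c(OCc4ccccc4)c1)[C@H](O)[C@H]3c1c(OCc4ccccc4)cc(OCc4ccccc4)c3c1O[C@H](c1ccc(OCc4ccccc4)c(OCc4ccccc4)c1)[C@H](O)C3)[C@@H](OCc4ccccc4)[C@@H](c1ccc(OCc4ccccc4)c(OCc4ccccc4)c1)O2 | intermediate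
27 | CNP0228086.1 | Oc1cc(O)c2c(c1)O[C@H](c1ccc(O)c(O)c1)[C@@H](O)[C@@H]2c1c(O)cc2c(c1O)[C@H](c1c(O)cc(O)c3c1O[C@H](c1ccc(O)c(O)c1)[C@H](O)[C@H]3c1c(O)cc(O)c3c1O[C@H](c1ccc(O)c(O)c1)[C@H](O)C3)[C@@H](O)[C@@H](c1ccc(O)c(O)c1)O2 | target

## Step count and risks

Total step count: 17. Longest linear sequence: 9 steps (3, 4, 5, 6, 7, 8, 12, 16, 17).

Steps most likely to fail:

1. Step 6 (Proposed new method). What may go wrong: loss of LiF from the aryllithium before it has acylated the amide, competing deprotonation of benzylic ether positions by the excess amide base, collapse of the hemiaminal in the flask followed by enolisation, or epimerisation at C3 when the 2,3-cis ketone is released. Fallback (known reactions only; the O1–C8a bond is still the ring-closing bond but is made by palladium catalysis at the alcohol oxidation level): it sets out from 9 and commercial 1,3-bis(benzyloxy)-5-bromobenzene. The arene is iodinated para to one benzyloxy group (NIS, cat. TFA, MeCN) to give 1,5-bis(benzyloxy)-3-bromo-2-iodobenzene F1. Iodine–magnesium exchange (i-PrMgCl·LiCl, THF, −40 °C) gives [2,4-bis(benzyloxy)-6-bromophenyl]magnesium chloride F2, which does not eliminate at this temperature. F2 is added to 9 (hydroxyl first deprotonated by i-PrMgCl) to give (2S,3R)-2-(benzyloxy)-1-[2,4-bis(benzyloxy)-6-bromophenyl]-3-[3,4-bis(benzyloxy)phenyl]-3-hydroxypropan-1-one F3. NaBH4 reduction gives the corresponding 1,3-diol F4 (C1 epimers). Intramolecular aryl etherification (Pd(OAc)2, 2-(di-tert-butylphosphino)-1,1'-binaphthyl, Cs2CO3, toluene, 70 °C) closes the pyran with retention at C2 to give 3,5,7,3',4'-penta-O-benzyl-epicatechin-4-ol F5. NBS bromination at C8, the more reactive free position of 5,7-dialkoxyflavans, brings the route back at 15.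

2. Step 12. What may go wrong: poor facial selectivity at C4 of unit A (4α against 4β), or slow attack by the hindered, bromine-deactivated C6 of 16 so that the cation decays before it is captured. Fallback (neighbouring-group participation instead of inherent facial bias): it sets out from 20, which is acetylated (Ac2O, pyridine, DMAP) to 3-O-acetyl-6,8-dibromo-5,7,3',4'-tetra-O-benzyl-4β-(2-ethoxyethoxy)-(+)-catechin F6. Ionisation with TMSOTf at −78 °C should give the acetoxonium ion bridged on the β face, which C6 of 16 opens from the α face to give the 3-O-acetate of the A–B dimer F7. Methanolysis (K2CO3, MeOH/THF) removes the acetate and the route comes back at 21.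

3. Step 16. What may go wrong: iodination of the electron-rich nucleophile 25 by the thiophilic activator, or incomplete activation of the hindered sulfide with loss of the late-stage dimers. Fallback (separate activation from coupling, then hard Lewis acid chemistry): it sets out from 21, which is treated with I2/Ag2O in the presence of 2-ethoxyethanol as the only nucleophile to give the A–B dimer 4β-(2-ethoxyethyl) ether F8. F8 is then coupled with 25 by the O-leaving-group method (Yb(OTf)3, CH2Cl2, rt), and the route comes back at 26.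

Further compounds

F1 | step 6 | 1,5-bis(benzyloxy)-3-bromo-2-iodobenzene | Brc1cc(OCc2ccccc2)cc(OCc2ccccc2)c1I
F2 | step 6 | [2,4-bis(benzyloxy)-6-bromophenyl]magnesium chloride | Cl[Mg]c1c(Br)cc(OCc2ccccc2)cc1OCc1ccccc1
F3 | step 6 | (2S,3R)-2-(benzyloxy)-1-[2,4-bis(benzyloxy)-6-bromophenyl]-3-[3,4-bis(benzyloxy)phenyl]-3-hydroxypropan-1-one | O=C(c1c(Br)cc(OCc2ccccc2)cc1OCc1ccccc1)[C@@H](OCc1ccccc1)[C@@H](c1ccc(OCc2ccccc2)c(OCc2ccccc2)c1)O
F4 | step 6 | 2-(benzyloxy)-1-[2,4-bis(benzyloxy)-6-bromophenyl]-3-[3,4-bis(benzyloxy)phenyl]propane-1,3-diol (2,3-syn, C1 epimers) | OC(c1c(Br)cc(OCc2ccccc2)cc1OCc1ccccc1)[C@@H](OCc1ccccc1)[C@@H](c1ccc(OCc2ccccc2)c(OCc2ccccc2)c1)O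
F5 | step 6 | 3,5,7,3',4'-penta-O-benzyl-epicatechin-4-ol (C4 epimers) | c1c(OCc3ccccc3)cc2c(c1OCc3ccccc3)C(O)[C@@H](OCc3ccccc3)[C@@H](c1ccc(OCc3ccccc3)c(OCc3ccccc3)c1)O2
F6 | step 12 | 3-O-acetyl-6,8-dibromo-5,7,3',4'-tetra-O-benzyl-4β-(2-ethoxyethoxy)-(+)-catechin | c1ccccc1COc1c(Br)c(OCc3ccccc3)c2c(c1Br)O[C@H](c1ccc(OCc3ccccc3)c(OCc3ccccc3)c1)[C@@H](OC(C)=O)[C@H]2OCCOCC
F7 | step 12 | [3-O-acetyl-6,8-dibromo-5,7,3',4'-tetra-O-benzylcatechin]-(4α→6)-[8-bromo-3,5,7,3',4'-penta-O-benzyl-4β-(2,6-dimethylphenylsulfanyl)epicatechin] | c1ccccc1COc1c(Br)c(OCc3ccccc3)c2c(c1Br)O[C@H](c1ccc(OCc3ccccc3)c(OCc3ccccc3)c1)[C@@H](OC(C)=O)[C@@H]2c1c(OCc3ccccc3)c(Br)c2c(c1OCc3ccccc3)[C@H](Sc1c(C)cccc1C)[C@@H](OCc3ccccc3)[C@@H](c1ccc(OCc3ccccc3)c(OCc3ccccc3)c1)O2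
F8 | step 16 | [6,8-dibromo-5,7,3',4'-tetra-O-benzylcatechin]-(4α→6)-[8-bromo-3,5,7,3',4'-penta-O-benzyl-4β-(2-ethoxyethoxy)epicatechin] | c1ccccc1COc1c(Br)c(OCc3ccccc3)c2c(c1Br)O[C@H](c1ccc(OCc3ccccc3)c(OCc3ccccc3)c1)[C@@H](O)[C@@H]2c1c(OCc3ccccc3)c(Br)c2c(c1OCc3ccccc3)[C@H](OCCOCC)[C@@H](OCc3ccccc3)[C@@H](c1ccc(OCc3ccccc3)c(OCc3ccccc3)c1)O2
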